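## Analysis of the target

The target is a flavonol, 2-(2,4-dihydroxy-5-methoxyphenyl)-3,5-dihydroxy-7,8-dimethoxy-4H-chromen-4-one. Ring A (C4a, C5 to C8, C8a) carries 5-OH, 7-OMe and 8-OMe. Ring C (O1, C2, C3, C4) carries the C4 carbonyl and the 3-OH. Ring B (C1' to C6') sits on C2 and carries 2'-OH, 4'-OH and 5'-OMe. There is no stereocenter, so the problem is one of regiochemistry and of telling seven oxygen functions apart: four free hydroxyls and three methyl ethers.

The free compound is an electron-rich polyphenol. The 3-hydroxy-pyranone and the para-related 2'-OH/5'-OMe pair of ring B are prone to oxidation, above all in base. A 5-hydroxy-7,8-dioxygenated ring A can also isomerise to the 5,6,7 pattern by opening and reclosing ring C in hot strong protic acid. The phenols should therefore be set free last, under cold Lewis-acidic conditions.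

The feature that carries the plan is C2. It is bonded to C1' of ring B, to C3 and to O1, so it stands at the oxidation level of a carboxylic acid. It can therefore enter as carbon monoxide between a ring B aryl bromide and the methyl carbon of a ring A ortho-hydroxyacetophenone, whose hydroxyl is already the future O1.

## Retrosynthetic reasoning

**Target 14 to flavonol 13.** The two O–CH2Ph bonds at C2' and C4' and the O–CH3 bond at C5 are cut last. Benzyl ethers ionise under a boron halide Lewis acid, and the C5 methyl ether is the only one that can chelate that Lewis acid to the C4 carbonyl. One operation should therefore free three hydroxyls while the 7-, 8- and 5'-methoxy groups stay. Everything before this step is then free of ring B phenols and tolerates base, palladium and oxidant.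

**13 to flavone 11 (through epoxide 12).** The C3–O bond is cut. The C2=C3 bond of 11 can take up one oxygen atom from a neutral oxygen-transfer reagent to give 12, and acid opens 12 at C2 to the 3-hydroxy enone. The oxygen is put in after ring C exists because the key step delivers C3 as a CH2 group. It is put in before deprotection because a free 5-OH would deactivate the double bond by hydrogen bonding to the carbonyl.

**11 to diketone 10.** The O1–C2 bond is cut. In 10 the ring A hydroxyl is six atoms from the carbonyl next to ring B, so acid-catalysed addition and loss of water close ring C with no further reagent.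

**10 to acetophenone 3, bromide 8 and carbon monoxide 9.** The bonds C1'–C2 and C2–C3 are cut together. Both end at C2, which is then a single carbon atom at the right oxidation level. The cut leaves two arenes that already carry their full substitution patterns. Cutting elsewhere in ring C (O1–C8a or C4–C4a) would put the burden on a ring A nucleophile whose regiochemistry is harder to fix. The forward reaction has to join three components at one carbon and must not couple the aryl group directly to the enolate.

**3 to tetramethoxybenzene 1 (through ketone 2).** The aryl–acyl bond is cut and the ortho methyl ether is restored. The two free positions of 1 are equivalent, so acylation has no regiochemical choice. The same Lewis acid should then remove the ortho methoxy group that is flanked on both sides, which leaves the free hydroxyl where O1 is needed.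

**8 to phenol 7, aldehyde 5 (through formate 6) and bromo aldehyde 4.** The methyl ether is cut first, then the phenolic C–O bond is traced back to a formyl group (peracid oxidation with aryl migration), then the two benzyl ethers are cut. In 4 the bromine already stands para to one hydroxyl and meta to the formyl carbon, so no halogenation of an electron-rich arene is needed. The formyl group marks the carbon that becomes C5'–OMe.

## Alternatives that were turned down

**Alternative 1: ring A built by cyclobutenone ring expansion.**
- Disconnection: C4a–C5, with ring A assembled from a four-membered ring and a dihydropyran that already carries ring B.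
- Forward key step: heating cyclobutenone A2 opens the four-membered ring to a dienylketene. The ketene carbon bonds to the dihydropyran carbon that becomes C4a, and tautomerisation gives the phenol A1.
- For: the ring A pattern is fixed by construction, and the C5 hydroxyl emerges free. On these two points it is stronger than the chosen plan, which depends on a chelation-controlled demethylation at each end of the route.
- Against: A1 is a 4-silyloxyflavan. Ring C must still be desilylated, oxidised at C4, dehydrogenated across C2–C3 and hydroxylated at C3, all with a free 5-OH in place. Two stereocenters are made only to be destroyed. A2 needs a metalated dihydropyran and a four-membered electrophile, each with its own multistep preparation.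
- Comparison: the chosen plan buys the ring A pattern in 1 and forms ring C at the flavone oxidation level, so only one oxidation remains after the key step.

**Alternative 2: ring C closed at C4–C4a by cycloacylation.**
- Disconnection: C4–C4a, with O1–C2 already present as an aryl vinyl ether.
- Forward key step: the acrylic acid A4 is activated as a mixed anhydride and acylates the only free ortho carbon of its trimethoxyphenoxy group to give the tribenzyl flavonol A3.
- For: the C3 oxygen is present from the start, so there is no late oxidation. The cyclisation has only one possible site. A3 would reach the target in one Lewis acid step. On the C3 oxygen and on the number of steps after the key step it is stronger than the chosen plan.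
- Against: A4 is a tetrasubstituted enol ether acid with three different substituents and one required geometry (carboxyl cis to the aryloxy group). Its assembly is long and its geometry uncertain. The wrong isomer presents the activated acyl group to C6' of ring B and would close an indenone. The strongly acidic acylating medium meets three benzyl ethers next to very electron-rich rings, which invites benzyl transfer. The phenol half is not a commodity chemical.
- Comparison: the chosen plan has no alkene geometry to control and starts from catalogue arenes. It pays for this with one oxidation at C3.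

**Alternative 3: Auwers ring expansion of an aurone dibromide.**
- Disconnection: O1–C2, formed while a five-membered coumaranone is enlarged to ring C.
- Forward key step: hot aqueous-alcoholic hydroxide opens the coumaranone of dibromide A6. The freed ring A phenoxide attacks the benzylic carbon, and loss of bromide gives the flavonol A5.
- For: the 3-OH is created in the ring-forming step. On this point it is stronger than the chosen plan.
- Against: making A6 requires adding bromine across an exocyclic double bond in a molecule whose ring A has a free position between two methoxy groups, so nuclear bromination competes. The mesylates that deactivate ring B must survive hot hydroxide. If the 2'-mesylate is lost, the phenoxide next to the benzylic bromide can expel it. The bicyclic core of A6 would have to be derived from 3 in extra steps. The end game needs two different deprotections, mesylate cleavage and C5 demethylation.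
- Comparison: the chosen plan uses no halogenation of an electron-rich arene, no hot hydroxide on a protected polyphenol, and a single final deprotection.

Key step: step 5

Assumption: 1,2,3,5-tetramethoxybenzene and 5-bromo-2,4-dihydroxybenzaldehyde are taken as catalogue compounds, and carbon monoxide is supplied at about 1 atm from a balloon or a two-chamber vessel.

## Route

Step 1
Reactants: 1 1,2,3,5-tetramethoxybenzene
Product: 3 1-(2-hydroxy-3,4,6-trimethoxyphenyl)ethanone, via 2,3,4,6-tetramethoxyacetophenone 2 (not isolated)
Conditions: AcCl (1.2 equiv), AlCl3 (2.5 equiv), Et2O, 0 °C to reflux; aq. HCl work-up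
Reagents that add atoms: acetyl chloride, CC(=O)Cl
Why: Friedel–Crafts acylation can only occur at the two equivalent free positions of 1; AlCl3 chelated between the new carbonyl and an ortho methoxy group then cleaves the methoxy flanked by the 3-methoxy group (twisted out of plane, more basic, strain relieved), and the aluminium phenoxide chelate should protect the second ortho methoxy group.

Step 2
Reactants: 4 5-bromo-2,4-dihydroxybenzaldehyde
Product: 5 2,4-bis(benzyloxy)-5-bromobenzaldehyde
Conditions: BnBr (2.5 equiv), K2CO3, DMF, 70 °C
Reagents that add atoms: benzyl bromide, BrCc1ccccc1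
Why: Williamson etherification of both phenols; heating is needed because the 2-OH is hydrogen-bonded to the formyl group.

Step 3
Reactants: 5 2,4-bis(benzyloxy)-5-bromobenzaldehyde
Product: 7 2,4-bis(benzyloxy)-5-bromophenol, via aryl formate 6 (not isolated)
Conditions: mCPBA, CH2Cl2, 0 °C to rt; then K2CO3 (cat.), MeOH, rt
Reagents that add atoms: mCPBA, O=C(OO)c1cccc(Cl)c1
Why: Baeyer–Villiger (Dakin-type) oxidation; the aryl group with ortho and para alkoxy donors migrates in preference to hydrogen, and the formate is removed by methanolysis in the same flask.

Step 4
Reactants: 7 2,4-bis(benzyloxy)-5-bromophenol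
Product: 8 1,5-bis(benzyloxy)-2-bromo-4-methoxybenzene
Conditions: MeI, K2CO3, acetone, reflux
Reagents that add atoms: iodomethane, CI
Why: Williamson O-methylation of the only free phenol; this fixes the 5'-methoxy group beside the 4'-benzyloxy group.

Step 5
Reactants: 3 1-(2-hydroxy-3,4,6-trimethoxyphenyl)ethanone, 8 1,5-bis(benzyloxy)-2-bromo-4-methoxybenzene, 9 carbon monoxide
Product: 10 1-[2,4-bis(benzyloxy)-5-methoxyphenyl]-3-(2-hydroxy-3,4,6-trimethoxyphenyl)propane-1,3-dione
Conditions: Pd(dba)2 (5 mol %), Xantphos (5 mol %), NaN(SiMe3)2 (3.2 equiv), CO (1 atm), dioxane, 80 °C; cold dilute HCl quench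
Reagents that add atoms: none
Why: Zerovalent palladium carrying Xantphos inserts into the C–Br bond of 8, and carbon monoxide 9 then inserts into the aryl–palladium bond to give an aroyl complex of divalent palladium. NaN(SiMe3)2 converts 3 into its phenoxide–enolate dianion, whose enolate carbon replaces bromide on palladium, and C–C reductive elimination releases the 1,3-diketone and returns zerovalent palladium, so C1'–C2 and C2–C3 are made in one catalytic cycle. The diketone is at once deprotonated by the third equivalent of base to a diketonate, which is too poor a nucleophile to be aroylated a second time. Should the phenoxide oxygen capture the aroyl group instead, the resulting ortho-acyloxyacetophenone undergoes the Baker–Venkataraman O-to-C acyl shift under the same base, so both pathways converge on 10. The closest known reaction type is the palladium-catalysed carbonylative alpha-arylation of aryl methyl ketones, 2-hydroxyacetophenones included, with aryl bromides. No ring is closed and no stereocenter is formed. The selectivity required is CO insertion ahead of enolate coupling, since direct alpha-arylation would give a deoxybenzoin lacking C2; the wide bite angle of Xantphos, the CO atmosphere and the ortho benzyloxy group of 8, which retards direct aryl–enolate coupling, all favour the acyl pathway. Benzyl and methyl ethers are inert to the catalyst and the base, and the hindered di-ortho-substituted ketone 3 has little tendency to self-condense.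

Step 6
Reactants: 10 1-[2,4-bis(benzyloxy)-5-methoxyphenyl]-3-(2-hydroxy-3,4,6-trimethoxyphenyl)propane-1,3-dione
Product: 11 2-[2,4-bis(benzyloxy)-5-methoxyphenyl]-5,7,8-trimethoxy-4H-chromen-4-one
Conditions: H2SO4 (cat.), AcOH, 80 °C
Reagents that add atoms: none
Why: Acid-catalysed cyclodehydration of an ortho-hydroxyaryl 1,3-diketone, the closing stage of the Baker–Venkataraman flavone synthesis; the phenol adds to the carbonyl next to ring B (6-exo-trig) and the hemiketal loses water to the pyranone, while catalytic acid in acetic acid should leave aryl benzyl and methyl ethers intact.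

Step 7
Reactants: 11 2-[2,4-bis(benzyloxy)-5-methoxyphenyl]-5,7,8-trimethoxy-4H-chromen-4-one
Product: 13 2-[2,4-bis(benzyloxy)-5-methoxyphenyl]-3-hydroxy-5,7,8-trimethoxy-4H-chromen-4-one, via flavone 2,3-epoxide 12 (not isolated)
Conditions: dimethyldioxirane (acetone solution, 2–3 equiv), CH2Cl2, 0 °C to rt, dark; evaporate; then p-TsOH·H2O (cat.), CH2Cl2, rt
Reagents that add atoms: dimethyldioxirane, CC1(C)OO1
Why: Dimethyldioxirane epoxidises the C2=C3 bond of flavones under neutral conditions; acid then opens the oxirane at C2 (cation stabilised by O1 and ring B) and loss of the C3 proton gives the 3-hydroxy enone. The epoxide is racemic and both of its stereocenters are erased on opening.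

Step 8
Reactants: 13 2-[2,4-bis(benzyloxy)-5-methoxyphenyl]-3-hydroxy-5,7,8-trimethoxy-4H-chromen-4-one
Product: 14 2-(2,4-dihydroxy-5-methoxyphenyl)-3,5-dihydroxy-7,8-dimethoxy-4H-chromen-4-one
Conditions: BCl3 (excess), pentamethylbenzene, CH2Cl2, −78 °C to 0 °C; MeOH quench, dilute aq. HCl work-up
Reagents that add atoms: none
Why: BCl3 cleaves aryl benzyl ethers at low temperature with pentamethylbenzene as a benzyl cation trap, and on warming it removes the C5 methyl group by chloride attack within the six-membered boron chelate to the C4 carbonyl. The 7-, 8- and 5'-methoxy groups have no chelating carbonyl neighbour and should remain.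

## Compound list

1 | 1,2,3,5-tetramethoxybenzene | COc1cc(OC)c(OC)c(OC)c1 | starting material
2 | 1-(2,3,4,6-tetramethoxyphenyl)ethanone (2,3,4,6-tetramethoxyacetophenone) | CC(=O)c1c(OC)cc(OC)c(OC)c1OC | intermediate (not isolated)
3 | 1-(2-hydroxy-3,4,6-trimethoxyphenyl)ethanone | CC(=O)c1c(OC)cc(OC)c(OC)c1O | intermediate
4 | 5-bromo-2,4-dihydroxybenzaldehyde | O=Cc1cc(Br)c(O)cc1O | starting material
5 | 2,4-bis(benzyloxy)-5-bromobenzaldehyde | O=Cc1cc(Br)c(OCc2ccccc2)cc1OCc1ccccc1 | intermediate
6 | 2,4-bis(benzyloxy)-5-bromophenyl formate | O=COc1cc(Br)c(OCc2ccccc2)cc1OCc1ccccc1 | intermediate (not isolated)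
7 | 2,4-bis(benzyloxy)-5-bromophenol | Oc1cc(Br)c(OCc2ccccc2)cc1OCc1ccccc1 | intermediate
8 | 1,5-bis(benzyloxy)-2-bromo-4-methoxybenzene | COc1cc(Br)c(OCc2ccccc2)cc1OCc1ccccc1 | intermediate
9 | carbon monoxide | [C-]#[O+] | starting material
10 | 1-[2,4-bis(benzyloxy)-5-methoxyphenyl]-3-(2-hydroxy-3,4,6-trimethoxyphenyl)propane-1,3-dione | O=C(CC(=O)c1cc(OC)c(OCc2ccccc2)cc1OCc1ccccc1)c1c(OC)cc(OC)c(OC)c1O | intermediate
11 | 2-[2,4-bis(benzyloxy)-5-methoxyphenyl]-5,7,8-trimethoxy-4H-chromen-4-one | O=c1cc(-c2cc(OC)c(OCc3ccccc3)cc2OCc2ccccc2)oc2c(OC)c(OC)cc(OC)c12 | intermediate
12 | 1a-[2,4-bis(benzyloxy)-5-methoxyphenyl]-3,4,6-trimethoxy-1a,7a-dihydro-7H-oxireno[2,3-b]chromen-7-one (2,3-epoxide of 11; racemic, cis-fused, one enantiomer drawn) | O=C1c2c(OC)cc(OC)c(OC)c2O[C@]2(c3cc(OC)c(OCc4ccccc4)cc3OCc3ccccc3)O[C@H]12 | intermediate (not isolated)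
13 | 2-[2,4-bis(benzyloxy)-5-methoxyphenyl]-3-hydroxy-5,7,8-trimethoxy-4H-chromen-4-one | O=c1c(O)c(-c2cc(OC)c(OCc3ccccc3)cc2OCc2ccccc2)oc2c(OC)c(OC)cc(OC)c12 | intermediate
14 | 2-(2,4-dihydroxy-5-methoxyphenyl)-3,5-dihydroxy-7,8-dimethoxy-4H-chromen-4-one | COc1cc(-c2oc3c(OC)c(OC)cc(O)c3c(=O)c2O)c(O)cc1O | target

## Step count and risks

Total: 8 steps. Longest linear sequence: 7 steps (4 to 14 through steps 2, 3, 4, 5, 6, 7 and 8). The ring A branch adds one step (step 1) before the convergence in step 5.

**Step 5 (key step).** The electron-rich, ortho-substituted bromide 8 undergoes oxidative addition slowly, and under CO the zerovalent palladium may be drained into inactive carbonyl species before turnover. Coupling without CO insertion or hydrodebromination could then take over. The fallback gives up the carbonylation and builds the same diketone by acyl transfer. It sets out from 8 and 3 and returns at 10. Bromine–lithium exchange on 8 (n-BuLi, THF, −78 °C) and quenching with CO2 should give 2,4-bis(benzyloxy)-5-methoxybenzoic acid F1. Oxalyl chloride with catalytic DMF converts it into 2,4-bis(benzyloxy)-5-methoxybenzoyl chloride F2. Acylation of the phenol of 3 (pyridine, DMAP) gives 2-acetyl-3,5,6-trimethoxyphenyl 2,4-bis(benzyloxy)-5-methoxybenzoate F3. KOH in pyridine, or KOtBu in THF, then effects the Baker–Venkataraman shift to 10.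

**Step 7.** The C2=C3 bond of a 5-methoxyflavone is an electron-poor, vinylogous-ester alkene and takes up oxygen slowly. Oxidation of the benzylic C–H bonds of the benzyl ethers, or of the alkoxy-rich arenes, may therefore compete, and the acid opening of the epoxide may be diverted to hydration. The fallback replaces oxygen transfer by metalation. It sets out from 11 and returns at 13. LiN(iPr)2 in THF at −78 °C deprotonates C3, and B(OMe)3 traps the anion as dimethyl {2-[2,4-bis(benzyloxy)-5-methoxyphenyl]-5,7,8-trimethoxy-4-oxo-4H-chromen-3-yl}boronate F4. Oxidation with H2O2 in AcOH then gives 13.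

**Step 8.** Three cleavages are asked of one reagent. If the mixture is kept cold the C5 methyl ether may survive. If it is warmed too far the doubly flanked 8-methoxy group, or the 5'-methoxy group beside the boron-bound 4'-oxygen, may also be lost. With too little scavenger the benzyl cations may alkylate the electron-rich rings. The fallback separates the two kinds of cleavage. It sets out from 13 and returns at 14. Hydrogenolysis (H2, Pd/C, EtOAc–MeOH) should give 2-(2,4-dihydroxy-5-methoxyphenyl)-3-hydroxy-5,7,8-trimethoxy-4H-chromen-4-one F5. AlCl3 in MeCN then removes only the chelated C5 methyl group to give 14.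

## Further compounds

F1 | step 5 | 2,4-bis(benzyloxy)-5-methoxybenzoic acid | COc1cc(C(=O)O)c(OCc2ccccc2)cc1OCc1ccccc1
F2 | step 5 | 2,4-bis(benzyloxy)-5-methoxybenzoyl chloride | COc1cc(C(=O)Cl)c(OCc2ccccc2)cc1OCc1ccccc1
F3 | step 5 | 2-acetyl-3,5,6-trimethoxyphenyl 2,4-bis(benzyloxy)-5-methoxybenzoate | CC(=O)c1c(OC)cc(OC)c(OC)c1OC(=O)c1cc(OC)c(OCc2ccccc2)cc1OCc1ccccc1
F4 | step 7 | dimethyl {2-[2,4-bis(benzyloxy)-5-methoxyphenyl]-5,7,8-trimethoxy-4-oxo-4H-chromen-3-yl}boronate | COB(OC)c1c(-c2cc(OC)c(OCc3ccccc3)cc2OCc2ccccc2)oc2c(OC)c(OC)cc(OC)c2c1=O
F5 | step 8 | 2-(2,4-dihydroxy-5-methoxyphenyl)-3-hydroxy-5,7,8-trimethoxy-4H-chromen-4-one | COc1cc(-c2oc3c(OC)c(OC)cc(OC)c3c(=O)c2O)c(O)cc1O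
A1 | alternative 1 | 7,8-dimethoxy-2-[5-methoxy-2,4-di(propan-2-yloxy)phenyl]-4-(triisopropylsilyloxy)chroman-5-ol (racemic, stereoisomer mixture) | COc1cc(O)c2c(c1OC)OC(c1cc(OC)c(OC(C)C)cc1OC(C)C)CC2O[Si](C(C)C)(C(C)C)C(C)C
A2 | alternative 1 | 3,4-dimethoxy-4-{6-[5-methoxy-2,4-di(propan-2-yloxy)phenyl]-4-(triisopropylsilyloxy)-5,6-dihydro-4H-pyran-2-yl}cyclobut-2-en-1-one (racemic, stereoisomer mixture) | COC1=CC(=O)C1(OC)C1=CC(O[Si](C(C)C)(C(C)C)C(C)C)CC(c2cc(OC)c(OC(C)C)cc2OC(C)C)O1
A3 | alternative 2 | 3-(benzyloxy)-2-[2,4-bis(benzyloxy)-5-methoxyphenyl]-5,7,8-trimethoxychromen-4-one | O=c1c(OCc2ccccc2)c(-c2cc(OC)c(OCc3ccccc3)cc2OCc2ccccc2)oc2c(OC)c(OC)cc(OC)c12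
A4 | alternative 2 | (2E)-2-(benzyloxy)-3-[2,4-bis(benzyloxy)-5-methoxyphenyl]-3-(2,3,5-trimethoxyphenoxy)prop-2-enoic acid | OC(=O)/C(OCc1ccccc1)=C(\Oc1cc(OC)cc(OC)c1OC)c1cc(OC)c(OCc2ccccc2)cc1OCc1ccccc1
A5 | alternative 3 | 3-hydroxy-5,7,8-trimethoxy-2-[5-methoxy-2,4-bis(methylsulfonyloxy)phenyl]chromen-4-one | O=c1c(O)c(-c2cc(OC)c(OS(C)(=O)=O)cc2OS(C)(=O)=O)oc2c(OC)c(OC)cc(OC)c12
A6 | alternative 3 | 2-bromo-2-{bromo[5-methoxy-2,4-bis(methylsulfonyloxy)phenyl]methyl}-4,6,7-trimethoxy-1-benzofuran-3(2H)-one (racemic, stereoisomer mixture) | O=C1c2c(OC)cc(OC)c(OC)c2OC1(Br)C(Br)c1cc(OC)c(OS(C)(=O)=O)cc1OS(C)(=O)=O
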